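**Retrosynthetic overview**

1. The target is (S)-5-hydroxy-5-nonadecylcyclohex-2-en-1-one (ring atoms: C1 carbonyl, C2=C3, C4 allylic CH2, C5 carbinol, C6). The enone is made last by oxidising the allylic C1 carbinol, so the ring is closed at the diol oxidation level.
2. The key disconnection is C4–C5. The feature that allows it is that the tertiary C5–OH is homoallylic to the ring C2=C3 bond (HO–C5–C4–C3=C2), which is the retron of an allyl transfer with allylic inversion.
3. Read backwards, C4 is the terminus of a vinyl group on C2, and C2 also carries a CMe2–OH group. Forwards, that hydroxyl ties itself to the C5 ketone as a temporary oxane ring (lactol, then oxocarbenium ion). A 2-oxonia-Cope shift then closes the carbocycle, places the alkene at C2=C3, carries the C2 configuration to C5, erases the C2 stereocentre and expels the tether as acetone.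
4. The acyclic precursor comes from an aldol union of henicosan-2-one with an α-vinyl aldehyde. The aldehyde's single stereocentre comes from Sharpless epoxidation of prenol and SN2 opening with a vinyl copper reagent.
5. Ring order: the temporary oxane ring, then the cyclohexene ring, then cleavage of the oxane ring, all in one operation. No other ring is made.

Key step: step 8

Assumption: the carbinol carbon created in the aldol step (the later C1) is carried as a mixture of epimers; this is immaterial because it becomes the ketone carbon and takes no part in the stereochemical relay.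

**Route**

Step 1
Reactants: 1 3-methylbut-2-en-1-ol (prenol)
Product: 2 [(2S)-3,3-dimethyloxiran-2-yl]methanol
Conditions: Ti(OiPr)4 (5 mol %), L-(+)-diethyl tartrate (6 mol %), t-BuOOH, 4 Å MS, CH2Cl2, −20 °C
Reagents that add atoms: tert-butyl hydroperoxide, CC(C)(C)OO
Why: Sharpless asymmetric epoxidation of a primary allylic alcohol, in which the L-(+)-tartrate ligand directs oxygen to the face that gives the (S)-epoxide, the source of all chirality in the route.

Step 2
Reactants: 2 [(2S)-3,3-dimethyloxiran-2-yl]methanol
Product: 3 (2R)-2-ethenyl-3-methylbutane-1,3-diol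
Conditions: CH2=CHMgBr (3 equiv), CuI (10 mol %), THF, −40 to −10 °C; aq. NH4Cl
Reagents that add atoms: vinylmagnesium bromide, C=C[Mg]Br
Why: Copper-catalysed SN2 opening of a 2,3-epoxy alcohol by a Grignard reagent, in which the fully substituted epoxide carbon cannot be attacked, so the vinyl group enters at the secondary carbon with inversion and sets the (R) centre that later directs the ring closure.

Step 3
Reactants: 3 (2R)-2-ethenyl-3-methylbutane-1,3-diol
Product: 4 (2R)-2-ethenyl-3-methyl-1,3-bis(triethylsilyloxy)butane
Conditions: TESOTf (2.5 equiv), 2,6-lutidine, CH2Cl2, −78 to 0 °C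
Reagents that add atoms: triethylsilyl trifluoromethanesulfonate, CC[Si](CC)(CC)OS(=O)(=O)C(F)(F)F
Why: Exhaustive silylation with a silyl triflate, which is reactive enough for the tertiary hydroxyl and touches no stereocentre.

Step 4
Reactants: 4 (2R)-2-ethenyl-3-methyl-1,3-bis(triethylsilyloxy)butane
Product: 5 (2S)-2-ethenyl-3-methyl-3-(triethylsilyloxy)butanal
Conditions: (COCl)2, DMSO, CH2Cl2, −78 to −40 °C; Et3N, −78 to −20 °C; cold buffered work-up
Reagents that add atoms: none
Why: Swern oxidation in which the chlorosulfonium salt cleaves the primary triethylsilyl ether and oxidises it in the same flask while the hindered tertiary silyl ether survives, and the cold amine step keeps the α-stereocentre intact (the descriptor becomes (S) only because the CIP ranks change).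

Step 5
Reactants: 6 icosanoic acid
Product: 7 henicosan-2-one
Conditions: MeLi (2.2 equiv), THF, 0 °C to rt; poured into cold 1 M HCl
Reagents that add atoms: methyllithium, [Li]C
Why: Ketone synthesis from a carboxylic acid with an organolithium, in which addition to the lithium carboxylate stops at the dilithium gem-diolate and the methyl ketone appears only on acidic work-up.

Step 6
Reactants: 7 henicosan-2-one; 5 (2S)-2-ethenyl-3-methyl-3-(triethylsilyloxy)butanal
Product: 9 (3R)-3-ethenyl-4-hydroxy-2-methyl-2-(triethylsilyloxy)pentacosan-6-one, via lithium enolate 8 (not isolated)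
Conditions: LDA (1.05 equiv), THF, −78 °C; then 5, −78 °C; aq. NH4Cl
Reagents that add atoms: none
Why: Kinetic deprotonation on the methyl side gives lithium enolate 8, whose aldol addition to the α-branched aldehyde is fast at −78 °C, and the new carbinol centre forms as a mixture of epimers that converge later.

Step 7
Reactants: 9 (3R)-3-ethenyl-4-hydroxy-2-methyl-2-(triethylsilyloxy)pentacosan-6-one
Product: 10 (3R)-3-ethenyl-2,4-dihydroxy-2-methylpentacosan-6-one
Conditions: HF·pyridine, pyridine, THF, 0 °C to rt
Reagents that add atoms: none
Why: Fluoride-mediated cleavage of the tertiary silyl ether under buffered, essentially neutral conditions that should not provoke retro-aldol cleavage or dehydration of the β-hydroxy ketone.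

Step 8
Reactants: 10 (3R)-3-ethenyl-2,4-dihydroxy-2-methylpentacosan-6-one
Product: 14 (1S)-1-nonadecylcyclohex-4-ene-1,3-diol, via lactol 11 (not isolated), via ring oxocarbenium ion 12 (not isolated), via exocyclic oxocarbenium ion 13 (not isolated)
Conditions: Sn(OTf)2 (10 mol %), CH2Cl2, 0 °C to rt, N2 sweep; then AcOH/THF/H2O, rt
Reagents that add atoms: none
Why: Proposed new method: the tertiary hydroxyl adds to the ketone (6-exo-trig) to give lactol 11, Sn(OTf)2 ionises it to the cyclic oxocarbenium ion 12, and the vinyl group on the ring carbon opposite to the cationic carbon then undergoes a 2-oxonia-Cope [3,3] shift (or its stepwise Prins addition and Grob fragmentation) that forms the C4–C5 bond, breaks the bond to the CMe2 carbon and gives ion 13, which the water set free in the ionisation hydrolyses to 14 and acetone. The closest known reaction type is the acid-catalysed allyl transfer from tertiary homoallylic alcohols to aldehydes through the same 2-oxonia-Cope rearrangement, here run within one molecule and on a ketone, and the transition state has the 2-oxabicyclo[2.2.2]octane shape that acid closes easily in the 1,8-cineole series. The carbocycle is closed by attack of the terminal alkene carbon on the oxocarbenium carbon, a 6-endo-trig closure with respect to the alkene, through a boat-like six-centre array. The new quaternary centre is set by the vinyl-bearing centre alone: in that bicyclic array its three ring bonds (to CMe2, to the carbinol CH and to the vinyl CH) must pair with O, C6 and C4 on C5, so (R) can lead only to (5S) in the target numbering, and the controlling centre itself becomes the sp2 carbon C2. The step needs C–C bond formation to outrun loss of a proton from 12 and loss of water from the β-hydroxy ketone, and it needs the allyl unit to react with transposition; the gem-dimethyl group favours the lactol, the vinyl group is held 1,4 to the cationic carbon so that only its terminus can reach it, and acetone, a poor allyl acceptor that is swept out, makes the transfer irreversible.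

Step 9
Reactants: 14 (1S)-1-nonadecylcyclohex-4-ene-1,3-diol
Product: 15 (5S)-5-hydroxy-5-nonadecylcyclohex-2-en-1-one
Conditions: activated MnO2 (excess), CH2Cl2, rt
Reagents that add atoms: none
Why: Allylic oxidation with activated MnO2 converts only the allylic secondary alcohol, so both carbinol epimers converge on the enone while the tertiary alcohol, the sole stereocentre, and the acid- and base-sensitive β-hydroxy enone are left untouched.

**Compound list**

1 | 3-methylbut-2-en-1-ol (prenol) | CC(C)=CCO | starting material
2 | [(2S)-3,3-dimethyloxiran-2-yl]methanol | OC[C@@H]1OC1(C)C | intermediate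
3 | (2R)-2-ethenyl-3-methylbutane-1,3-diol | OC[C@@H](C=C)C(C)(C)O | intermediate
4 | (2R)-2-ethenyl-3-methyl-1,3-bis(triethylsilyloxy)butane | CC[Si](CC)(CC)OC[C@@H](C=C)C(C)(C)O[Si](CC)(CC)CC | intermediate
5 | (2S)-2-ethenyl-3-methyl-3-(triethylsilyloxy)butanal | O=C[C@@H](C=C)C(C)(C)O[Si](CC)(CC)CC | intermediate
6 | icosanoic acid | CCCCCCCCCCCCCCCCCCCC(=O)O | starting material
7 | henicosan-2-one | CCCCCCCCCCCCCCCCCCCC(C)=O | intermediate
8 | lithium enolate of 7 (lithium henicos-1-en-2-olate) | [Li]OC(=C)CCCCCCCCCCCCCCCCCCC | intermediate
9 | (3R)-3-ethenyl-4-hydroxy-2-methyl-2-(triethylsilyloxy)pentacosan-6-one (both C4 epimers) | CCCCCCCCCCCCCCCCCCCC(=O)CC(O)[C@@H](C=C)C(C)(C)O[Si](CC)(CC)CC | intermediate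
10 | (3R)-3-ethenyl-2,4-dihydroxy-2-methylpentacosan-6-one (both C4 epimers) | CCCCCCCCCCCCCCCCCCCC(=O)CC(O)[C@@H](C=C)C(C)(C)O | intermediate
11 | lactol, (3R)-3-ethenyl-2,2-dimethyl-6-nonadecyloxane-4,6-diol | CCCCCCCCCCCCCCCCCCCC1(O)CC(O)[C@@H](C=C)C(C)(C)O1 | intermediate
12 | ring oxocarbenium ion, (3R)-3-ethenyl-4-hydroxy-2,2-dimethyl-6-nonadecyl-2,3,4,5-tetrahydropyrylium | CCCCCCCCCCCCCCCCCCCC1=[O+]C(C)(C)[C@H](C=C)C(O)C1 | intermediate
13 | exocyclic oxocarbenium ion, [(1S)-3-hydroxy-1-nonadecylcyclohex-4-en-1-yl](propan-2-ylidene)oxonium | CCCCCCCCCCCCCCCCCCC[C@]1([O+]=C(C)C)CC=CC(O)C1 | intermediate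
14 | (1S)-1-nonadecylcyclohex-4-ene-1,3-diol (both C3 epimers) | CCCCCCCCCCCCCCCCCCC[C@]1(O)CC=CC(O)C1 | intermediate
15 | (5S)-5-hydroxy-5-nonadecylcyclohex-2-en-1-one | CCCCCCCCCCCCCCCCCCC[C@]1(O)CC=CC(=O)C1 | target

**Step count and risks**

Total step count: 9. Longest linear sequence: 8 steps (steps 1 to 4, then 6 to 9).

Most likely to fail, step 8 (proposed new method). The cyclic oxocarbenium ion may lose a proton to an enol ether, the β-hydroxy ketone may lose water, or the bicyclic cation may be captured before it fragments, each faster than the boat-like [3,3] array is reached. The fallback keeps the same bond and the same relay of chirality from the carbon next to the carbinol, but replaces the carbinol leaving group by silicon and uses only known reaction types. It sets out from 7 and comes back at 14.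
- Carbethoxylation of 7 on the methyl side (NaH, diethyl carbonate, THF, reflux) gives ethyl 3-oxodocosanoate F1.
- Ketalisation (ethylene glycol, TsOH, benzene, reflux) gives ethyl (2-nonadecyl-1,3-dioxolan-2-yl)acetate F2.
- DIBAL-H at −78 °C gives (2-nonadecyl-1,3-dioxolan-2-yl)acetaldehyde F3.
- Addition of (E)-[3-(dimethylphenylsilyl)allyl]diisopinocampheylborane (the antipode that gives the drawn adduct) gives the anti β-hydroxy allylsilane (2R,3S)-3-[dimethyl(phenyl)silyl]-1-(2-nonadecyl-1,3-dioxolan-2-yl)pent-4-en-2-ol F4.
- TBSOTf and 2,6-lutidine give its tert-butyldimethylsilyl ether F5.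
- PPTS in wet acetone frees the ketone (3S,4R)-4-(tert-butyldimethylsilyloxy)-3-[dimethyl(phenyl)silyl]pentacos-1-en-6-one F6.
- TiCl4 in CH2Cl2 at −78 °C closes the C4–C5 bond by an intramolecular Hosomi–Sakurai reaction (anti SE2′, chair transition state with the nonadecyl group expected equatorial) to give (1S,3R)-3-(tert-butyldimethylsilyloxy)-1-nonadecylcyclohex-4-en-1-ol F7.
- Bu4NF then gives 14 as its single (1S,3R) epimer.
- If the cyclisation favours the other face of the ketone, the epimers at the tertiary centre are separable at F7 and the antipodal borane is used.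

Step 6. Proton transfer from the α-branched, α-vinyl aldehyde to the basic lithium enolate may erode the configuration of the vinyl-bearing carbon or move the double bond into conjugation. Deprotonation of the ketone may also not be fully regioselective. The fallback generates the enolate regiospecifically and without base; it sets out from 7 and comes back at 9.
- Kinetic silylation of 7 (LDA, Me3SiCl, THF, −78 °C) gives trimethyl(henicos-1-en-2-yloxy)silane F8.
- NBS in THF at 0 °C gives 1-bromohenicosan-2-one F9, which is freed from any regioisomer by crystallisation.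
- SmI2 (2 equiv) in THF at −78 °C in the presence of 5 forms the samarium enolate at the brominated carbon only, and its Reformatsky-type addition gives 9.

Step 4. During the amine step the double bond may migrate into conjugation with the new aldehyde, the α-carbon may epimerise, or cleavage of the primary silyl ether may be incomplete. The fallback separates unmasking from oxidation and avoids any amine; it sets out from 4 and comes back at 5.
- PPTS in MeOH/CH2Cl2 at 0 °C removes only the primary triethylsilyl group to give (2R)-2-ethenyl-3-methyl-3-(triethylsilyloxy)butan-1-ol F10.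
- Dess–Martin periodinane buffered with NaHCO3 in CH2Cl2 at 0 °C oxidises it to 5.

Further compounds
F1 | step 8 | ethyl 3-oxodocosanoate | CCCCCCCCCCCCCCCCCCCC(=O)CC(=O)OCC
F2 | step 8 | ethyl (2-nonadecyl-1,3-dioxolan-2-yl)acetate | CCCCCCCCCCCCCCCCCCCC1(CC(=O)OCC)OCCO1
F3 | step 8 | (2-nonadecyl-1,3-dioxolan-2-yl)acetaldehyde | CCCCCCCCCCCCCCCCCCCC1(CC=O)OCCO1
F4 | step 8 | (2R,3S)-3-[dimethyl(phenyl)silyl]-1-(2-nonadecyl-1,3-dioxolan-2-yl)pent-4-en-2-ol | CCCCCCCCCCCCCCCCCCCC1(C[C@@H](O)[C@H](C=C)[Si](C)(C)c2ccccc2)OCCO1
F5 | step 8 | tert-butyldimethylsilyl ether of F4 | CCCCCCCCCCCCCCCCCCCC1(C[C@@H](O[Si](C)(C)C(C)(C)C)[C@H](C=C)[Si](C)(C)c2ccccc2)OCCO1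
F6 | step 8 | (3S,4R)-4-(tert-butyldimethylsilyloxy)-3-[dimethyl(phenyl)silyl]pentacos-1-en-6-one | CCCCCCCCCCCCCCCCCCCC(=O)C[C@@H](O[Si](C)(C)C(C)(C)C)[C@H](C=C)[Si](C)(C)c1ccccc1
F7 | step 8 | (1S,3R)-3-(tert-butyldimethylsilyloxy)-1-nonadecylcyclohex-4-en-1-ol | CCCCCCCCCCCCCCCCCCC[C@]1(O)CC=C[C@H](O[Si](C)(C)C(C)(C)C)C1
F8 | step 6 | trimethyl(henicos-1-en-2-yloxy)silane | C=C(O[Si](C)(C)C)CCCCCCCCCCCCCCCCCCC
F9 | step 6 | 1-bromohenicosan-2-one | BrCC(=O)CCCCCCCCCCCCCCCCCCC
F10 | step 4 | (2R)-2-ethenyl-3-methyl-3-(triethylsilyloxy)butan-1-ol | OC[C@@H](C=C)C(C)(C)O[Si](CC)(CC)CC
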